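The seven-membered ring (longipinane numbering) spans the C5···C10 diagonal of the cyclobutane C4–C5–C11–C10 through C6–C7–C8–C9, with O–C9 and C15 cis. C5–C10 is therefore taken as the central σ bond of a bicyclo[1.1.0]butane and C6–C9 as a 4-silyloxy-3-methyl-2-pyrone, whose lactone joins O–C9 to C15 and whose silyl group is tied to the C4 wing. A photoredox radical-cation (4+3) cycloaddition forms C5–C6 and C9–C10 with inversion at both bridgeheads, closing the seven-membered ring and setting C5, C6, C9 and C10. Since the new bridge enters on the endo face, the wings carry exo C1 and C3 only; aldol condensation and cuprate addition then close the six-membered ring.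

Key step: step 8

Remark (numbering): C1 ketone carbon, C2 its CH2, C3 the CH carrying methyl C12, C4 and C11 the cyclobutane CH groups bound to C3 and C1, C5 the cyclobutane CH bound to C6, C6 the quaternary carbon with methyl C14 and hydroxymethyl C15, C7 and C9 the angeloyloxy carbons, C8 the CH2 between them, C10 the cyclobutane carbon with methyl C13.
Remark (abbreviations): TBS = tert-butyldimethylsilyl, TBDPS = tert-butyldiphenylsilyl, TMS = trimethylsilyl, TIPDS = 1,1,3,3-tetraisopropyldisiloxane-1,3-diyl, DPTI = 4,5-diphenyl-1-(trifluoromethylsulfonyl)imidazolidin-2-one bound as its amidate.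
Remark (geometry): a bicyclobutane bridgehead is attacked along the extension of the central bond, that is with inversion, so both new bonds of step 8 end on the face of the wing hydrogens. A bridge across the wings would block that face, which is why the C1–C2–C3 bridge is closed only after step 8.
Remark (assumptions): the antipode of the catalyst of step 1 that gives the (1S) ester is used; the copper carbene of step 4 is assumed to add to the cyclopropene faster than the metal opens it; the excited acridinium of step 8 is assumed to oxidise the bicyclobutane of 14.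

Step 1
Reactants: 1 propyne; 2 ethyl diazoacetate
Product: 3 ethyl (1S)-2-methylcycloprop-2-ene-1-carboxylate
Conditions: Rh2(OAc)(DPTI)3 (0.5 mol%), 1 (3 equiv, condensed), CH2Cl2, slow addition of 2, 0 °C → rt
Reagents that add atoms: none
Why: Dirhodium-carbene [2+1] cycloaddition to the terminal alkyne (cyclopropenation) should give the cyclopropene, and the chiral amidate ligands differentiate the two faces of the carbene so that the sp3 carbon (future C4) is set as (S).

Step 2
Reactants: 3 ethyl (1S)-2-methylcycloprop-2-ene-1-carboxylate
Product: 4 [(1S)-2-methylcycloprop-2-en-1-yl]methanol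
Conditions: DIBAL-H (2.2 equiv), Et2O, −78 → −20 °C; aq. Rochelle salt
Reagents that add atoms: none
Why: Hydride reduction of the ester at low temperature should give the cyclopropenylcarbinol without hydrometallation of the strained alkene and without touching the stereocentre.

Step 3
Reactants: 4 [(1S)-2-methylcycloprop-2-en-1-yl]methanol
Product: 5 tert-butyldimethyl{[(1S)-2-methylcycloprop-2-en-1-yl]methoxy}silane
Conditions: TBSCl, imidazole, CH2Cl2, 0 °C
Reagents that add atoms: tert-butyldimethylsilyl chloride, CC(C)(C)[Si](C)(C)Cl
Why: Standard silylation of the primary alcohol, which removes O–H insertion from step 4 and supplies the bulk that sends the carbene to the opposite face.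

Step 4
Reactants: 5 tert-butyldimethyl{[(1S)-2-methylcycloprop-2-en-1-yl]methoxy}silane; 2 ethyl diazoacetate
Product: 6 ethyl 4-exo-[(TBS-oxy)methyl]-1-methylbicyclo[1.1.0]butane-2-exo-carboxylate
Conditions: Cu(MeCN)4PF6 (2 mol%), CH2Cl2, 0 °C, syringe-pump addition of 2; chromatography to remove the endo-ester isomer
Reagents that add atoms: none
Why: Copper-carbene cyclopropanation of the strained cyclopropene double bond (the second stage of the classical alkyne-to-bicyclobutane double carbene addition) should occur anti to the silyloxymethyl group, which makes that group exo on the future C4, and should place the ester exo on the new wing carbon (future C11) for steric reasons; the two bridgeheads (future C5 and C10) are fixed by the cage.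

Step 5
Reactants: 6 ethyl 4-exo-[(TBS-oxy)methyl]-1-methylbicyclo[1.1.0]butane-2-exo-carboxylate
Product: 9 1-[4-exo-(hydroxymethyl)-1-methylbicyclo[1.1.0]butan-2-exo-yl]ethan-1-one, via α-silyl ketone 7 (not isolated), via methyl ketone silyl ether 8 (not isolated)
Conditions: TMSCH2Li (2.5 equiv), pentane–THF, 0 °C; MeOH; then TBAF, AcOH, THF, 0 °C → rt
Reagents that add atoms: (trimethylsilyl)methyllithium, [Li]C[Si](C)(C)C
Why: Addition of (trimethylsilyl)methyllithium to the ester stops at the α-silyl ketone because this is deprotonated in the flask, methanol then effects protodesilylation to the methyl ketone and buffered fluoride removes the TBS ether; the exo acetyl group at C11 is the more stable epimer and is not at risk.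

Step 6
Reactants: 10 ethyl 2-methyl-3-oxobutanoate
Product: 12 4-hydroxy-3-methyl-2H-pyran-2-one, via dioxo ester 11 (not isolated)
Conditions: NaH, THF, 0 °C; n-BuLi, 0 °C; HCO2Et, −78 → 0 °C; aq. HCl; then crude 11, DBU (cat.), PhMe, 80 °C
Reagents that add atoms: ethyl formate, CCOC=O
Why: γ-Formylation of the acetoacetate dianion followed by lactonisation of the enol onto the ester is the usual 4-hydroxy-2-pyrone synthesis from 3,5-dioxo esters.

Step 7
Reactants: 9 1-[4-exo-(hydroxymethyl)-1-methylbicyclo[1.1.0]butan-2-exo-yl]ethan-1-one; 12 4-hydroxy-3-methyl-2H-pyran-2-one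
Product: 14 TIPDS-tethered pyrone–bicyclobutane (one silicon on the CH2–O of 9 and the other on O4 of the pyrone), via chlorodisiloxane 13 (not isolated)
Conditions: TIPDSCl2 (1.05 equiv), imidazole, CH2Cl2, −30 °C; then 12, Et3N, DMAP (cat.), 0 °C → rt
Reagents that add atoms: 1,3-dichloro-1,1,3,3-tetraisopropyldisiloxane, CC(C)[Si](Cl)(C(C)C)O[Si](Cl)(C(C)C)C(C)C
Why: Stepwise silylation, in which the primary alcohol reacts at one silicon and the acidic 4-hydroxyl of the pyrone then displaces the second chloride, should give the vinylogous silyl ester that serves both as temporary tether and as silyl dienol ether nucleophile for step 8.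

Step 8
Reactants: 14 TIPDS-tethered pyrone–bicyclobutane
Product: 16 3-hydroxy-1,7-dioxo-12-nor-2,3-secolongipinan-15,9-olide (C11 acetyl and C4 hydroxymethyl on the cyclobutane face opposite to the C6–C9 bridge; lactone on the C11 side), via silyl enol ether 15 (not isolated)
Conditions: 9-mesityl-3,6-di-tert-butyl-10-phenylacridinium tetrafluoroborate (5 mol%), MeCN–CH2Cl2, 2 mM, degassed, blue LEDs, rt; then HF·pyridine, THF, 0 °C
Reagents that add atoms: none
Why: Proposed new method: the excited acridinium should oxidise the electron-rich C5–C10 σ bond of the bicyclobutane to its radical cation, the tethered silyl dienol ether (pyrone C3) attacks the unsubstituted bridgehead C5 from the endo face along the extension of the central bond (C5–C6 bond, inversion at C5), and the tertiary cyclobutyl radical at C10 then adds to the C6 terminus of the resulting 4-silyloxypyrylium-type cation (C9–C10 bond) before back electron transfer gives silyl enol ether 15, which HF·pyridine cleaves at both Si–O bonds to the C7 ketone and the C3 carbinol. The closest known reaction types are photoredox [2π+2σ] cycloadditions of bicyclobutane radical cations with alkenes, nucleophilic capture of bicyclobutane radical cations with inversion, radical-cation Diels–Alder reactions and the Lewis-acid formal (4+3) cycloaddition of acyl bicyclobutanes with silyl dienol ethers to bicyclo[4.1.1]octanes. Two rings close: the ten-membered disiloxane ring in the first, tether-guided C–C bond formation, and the seven-membered carbocycle (C5, C6, C7, C8, C9, C10 plus C4 or C11) by 7-endo addition of the C10 radical to the cationic terminus, which completes a 6-oxabicyclo[3.2.2]nonene cage with bridgeheads C6 and C9. C5 and C10 are set by the double inversion inherent to bridgehead attack, which puts the four-carbon bridge on the face of the wing hydrogens and leaves the exo C1 and C3 substituents on the opposite face; C9 follows from C6 because the lactone can only bridge cis; C6 is set by the tether, which can span from the C3 oxygen to O7 in the closed cage only when the C7–C8 flank lies under the C4 wing and the lactone under the C11 wing. The step needs regioselectivity (pyrone C3 to C5, not to C10), secured by attack at the less substituted bridgehead with formation of the tertiary radical, and it needs ring closure to outrun reduction of the C10 radical, which is the least secure point.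

Step 9
Reactants: 16 3-hydroxy-1,7-dioxo-12-nor-2,3-secolongipinan-15,9-olide
Product: 17 1,3,7-trioxo-12-nor-2,3-secolongipinan-15,9-olide (C3 aldehyde on C4)
Conditions: Dess–Martin periodinane, CH2Cl2, 0 °C → rt
Reagents that add atoms: none
Why: Dess–Martin oxidation of the primary carbinol (drawn from any bridged hemiketal with the C1 ketone by equilibrium) should give the aldehyde under neutral conditions that leave the β-acyloxy ketone and the lactone untouched.

Step 10
Reactants: 17 1,3,7-trioxo-12-nor-2,3-secolongipinan-15,9-olide
Product: 19 1,7-dioxo-12-norlongipin-2-en-15,9-olide, via aldol 18 (not isolated)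
Conditions: piperidine (20 mol%), AcOH (20 mol%), PhH, 4 Å MS, 50 °C
Reagents that add atoms: none
Why: Intramolecular aldol condensation of the methyl ketone (C2) with the cis-1,3-disposed aldehyde (C3) should close the six-membered ring (6-enolexo aldolisation) and dehydrate to the bridged enone, the weakly acidic amine salt being chosen so that the β-acyloxy ketone at C7 does not eliminate.

Step 11
Reactants: 19 1,7-dioxo-12-norlongipin-2-en-15,9-olide
Product: 20 7-oxo-1-(trimethylsilyloxy)longipin-1-en-15,9-olide
Conditions: Me2CuLi (from CuI and MeLi), TMSCl, THF, −78 °C; Et3N, cold aq. NaHCO3; used crude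
Reagents that add atoms: lithium dimethylcuprate, [Li+].C[Cu-]C; chlorotrimethylsilane, C[Si](C)(C)Cl
Why: TMSCl-accelerated conjugate addition of the methyl cuprate should occur on the enone face next to the C5 bridge (inner hydrogen) and anti to the C10 bridge, whose methyl C13 shields the other face, which sets C3 as in cuprate additions to apoverbenone-type enones, and the enolate is trapped as a silyl enol ether that masks the C1 ketone.

Step 12
Reactants: 20 7-oxo-1-(trimethylsilyloxy)longipin-1-en-15,9-olide
Product: 22 7,9,15-trihydroxylongipinan-1-one, via silyl enol ether triol 21 (not isolated)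
Conditions: LiAlH4, THF, −78 → 0 °C; then 1 M aq. HCl, 0 °C
Reagents that add atoms: none
Why: Hydride should attack the C7 ketone from the open face between the two two-atom bridges, anti to the cyclobutane, placing 7-OH cis to C14 and trans to C15, and should then open the lactone to the C9 and C15 carbinols while the silyl enol ether protects C1 until the acidic work-up releases the ketone.

Step 13
Reactants: 22 7,9,15-trihydroxylongipinan-1-one
Product: 23 15-(TBDPS-oxy)-7,9-dihydroxylongipinan-1-one
Conditions: TBDPSCl, imidazole, CH2Cl2, 0 °C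
Reagents that add atoms: tert-butyldiphenylsilyl chloride, CC(C)(C)[Si](Cl)(c1ccccc1)c1ccccc1
Why: Silylation with the bulky chlorosilane should take only the primary hydroxyl, since both secondary hydroxyls sit next to quaternary carbons.

Step 14
Reactants: 23 15-(TBDPS-oxy)-7,9-dihydroxylongipinan-1-one; 24 angelic acid
Product: 25 7,9-bis(angeloyloxy)-15-(TBDPS-oxy)longipinan-1-one
Conditions: 24 (2 × 2 equiv), 2,4,6-trichlorobenzoyl chloride, Et3N, PhMe, rt; then 23, PhMe, 80 °C
Reagents that add atoms: angelic acid (second equivalent), C/C=C(/C)C(=O)O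
Why: Yamaguchi esterification through the mixed anhydride, run without DMAP and with one equivalent of angelic acid consumed per hydroxyl, should acylate both secondary hydroxyls while keeping the Z geometry of the angeloyl groups.

Step 15
Reactants: 25 7,9-bis(angeloyloxy)-15-(TBDPS-oxy)longipinan-1-one
Product: 26 7,9-bis(angeloyloxy)-15-hydroxylongipinan-1-one
Conditions: HF·pyridine, pyridine, THF, 0 °C → rt
Reagents that add atoms: none
Why: Fluoride cleavage of the silyl ether under buffered acidic conditions should free the C15 hydroxyl without 1,3-acyl migration from O7.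

Compound list
1 | propyne | CC#C | starting material
2 | ethyl diazoacetate | CCOC(=O)C=[N+]=[N-] | starting material
3 | ethyl (1S)-2-methylcycloprop-2-ene-1-carboxylate | CC1=C[C@@H]1C(=O)OCC | intermediate
4 | [(1S)-2-methylcycloprop-2-en-1-yl]methanol | CC1=C[C@@H]1CO | intermediate
5 | tert-butyldimethyl{[(1S)-2-methylcycloprop-2-en-1-yl]methoxy}silane | CC1=C[C@@H]1CO[Si](C)(C)C(C)(C)C | intermediate
6 | ethyl 4-exo-[(TBS-oxy)methyl]-1-methylbicyclo[1.1.0]butane-2-exo-carboxylate | CC(C)(C)[Si](C)(C)OC[C@H]1[C@@H]2[C@@H](C(=O)OCC)[C@]12C | intermediate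
7 | 1-{4-exo-[(TBS-oxy)methyl]-1-methylbicyclo[1.1.0]butan-2-exo-yl}-2-(trimethylsilyl)ethan-1-one (not isolated) | CC(C)(C)[Si](C)(C)OC[C@H]1[C@@H]2[C@@H](C(=O)C[Si](C)(C)C)[C@]12C | intermediate
8 | 1-{4-exo-[(TBS-oxy)methyl]-1-methylbicyclo[1.1.0]butan-2-exo-yl}ethan-1-one (not isolated) | CC(C)(C)[Si](C)(C)OC[C@H]1[C@@H]2[C@@H](C(C)=O)[C@]12C | intermediate
9 | 1-[4-exo-(hydroxymethyl)-1-methylbicyclo[1.1.0]butan-2-exo-yl]ethan-1-one | OC[C@H]1[C@@H]2[C@@H](C(C)=O)[C@]12C | intermediate
10 | ethyl 2-methyl-3-oxobutanoate | CCOC(=O)C(C)C(C)=O | starting material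
11 | ethyl 2-methyl-3,5-dioxopentanoate (not isolated) | CCOC(=O)C(C)C(=O)CC=O | intermediate
12 | 4-hydroxy-3-methyl-2H-pyran-2-one | CC1=C(O)C=COC1=O | intermediate
13 | 3-chloro-1,1,3,3-tetraisopropyldisiloxanyl ether of 9 (not isolated) | CC(C)[Si](Cl)(C(C)C)O[Si](C(C)C)(C(C)C)OC[C@H]1[C@@H]2[C@@H](C(C)=O)[C@]12C | intermediate
14 | TIPDS-tethered pyrone–bicyclobutane, 1-[(bicyclobutanyl)methoxy]-3-[(3-methyl-2-oxo-2H-pyran-4-yl)oxy]-1,1,3,3-tetraisopropyldisiloxane | CC1=C(O[Si](C(C)C)(C(C)C)O[Si](C(C)C)(C(C)C)OC[C@H]2[C@@H]3[C@@H](C(C)=O)[C@]23C)C=COC1=O | intermediate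
15 | TIPDS-bridged silyl enol ether cage, O7 and the C3 oxygen joined by the disiloxane, C7=C8 enol ether, 15,9-olide (not isolated) | O1C2=C[C@@H](OC3=O)[C@]4(C)[C@@H](CO[Si](C(C)C)(C(C)C)O[Si]1(C(C)C)C(C)C)[C@@H]([C@H]4C(C)=O)[C@]23C | intermediate
16 | 3-hydroxy-1,7-dioxo-12-nor-2,3-secolongipinan-15,9-olide | O=C1C[C@@H](OC3=O)[C@]2(C)[C@@H](CO)[C@@H]([C@H]2C(C)=O)[C@]13C | intermediate
17 | 1,3,7-trioxo-12-nor-2,3-secolongipinan-15,9-olide | O=C1C[C@@H](OC3=O)[C@]2(C)[C@@H](C=O)[C@@H]([C@H]2C(C)=O)[C@]13C | intermediate
18 | 3-hydroxy-1,7-dioxo-12-norlongipinan-15,9-olide, C3 epimers (not isolated) | O=C1C[C@@H](OC4=O)[C@]2(C)[C@@H]3[C@@H]([C@H]2C(=O)CC3O)[C@]14C | intermediate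
19 | 1,7-dioxo-12-norlongipin-2-en-15,9-olide | O=C1C[C@@H](OC4=O)[C@]2(C)[C@@H]3[C@@H]([C@H]2C(=O)C=C3)[C@]14C | intermediate
20 | 7-oxo-1-(trimethylsilyloxy)longipin-1-en-15,9-olide | O=C1C[C@@H](OC4=O)[C@]2(C)[C@@H]3[C@@H]([C@H]2C(O[Si](C)(C)C)=C[C@H]3C)[C@]14C | intermediate
21 | 1-(trimethylsilyloxy)longipin-1-ene-7,9,15-triol (not isolated) | O[C@@H]1C[C@@H](O)[C@]2(C)[C@@H]3[C@@H]([C@H]2C(O[Si](C)(C)C)=C[C@H]3C)[C@@]1(C)CO | intermediate
22 | 7,9,15-trihydroxylongipinan-1-one | O[C@@H]1C[C@@H](O)[C@]2(C)[C@@H]3[C@@H]([C@H]2C(=O)C[C@H]3C)[C@@]1(C)CO | intermediate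
23 | 15-(TBDPS-oxy)-7,9-dihydroxylongipinan-1-one | O[C@@H]1C[C@@H](O)[C@]2(C)[C@@H]3[C@@H]([C@H]2C(=O)C[C@H]3C)[C@@]1(C)CO[Si](c1ccccc1)(c1ccccc1)C(C)(C)C | intermediate
24 | angelic acid, (Z)-2-methylbut-2-enoic acid | C/C=C(/C)C(=O)O | starting material
25 | 7,9-bis(angeloyloxy)-15-(TBDPS-oxy)longipinan-1-one | C/C=C(/C)C(=O)O[C@@H]1C[C@@H](OC(=O)/C(C)=C\C)[C@]2(C)[C@@H]3[C@@H]([C@H]2C(=O)C[C@H]3C)[C@@]1(C)CO[Si](c1ccccc1)(c1ccccc1)C(C)(C)C | intermediate
26 | 7,9-bis(angeloyloxy)-15-hydroxylongipinan-1-one | C/C=C(/C)C(=O)O[C@@H]1C[C@@H](OC(=O)/C(C)=C\C)[C@]2(C)[C@@H]3[C@@H]([C@H]2C(=O)C[C@H]3C)[C@@]1(C)CO | target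

Total step count: 15. Longest linear sequence: 14 steps (steps 1–5 and 7–15).

Steps most likely to fail

Step 8. The bicyclobutane radical cation may rearrange before it is captured, the silyl dienol ether may be desilylated or oxidised unproductively, or the C10 radical may be reduced before it closes the seven-membered ring. The fallback uses known radical chemistry, forms the two bonds in two successive operations and gives up the tether. It sets out from 9 and 12 and comes back to the route at 16. Bromination of 12 with N-bromosuccinimide in CH2Cl2 should give 3-bromo-3-methyl-2H-pyran-2,4(3H)-dione F1. Bromine-atom-transfer addition of F1 across the central bond of 9 (Et3B, air, CH2Cl2, −20 °C), the known mode of addition of polyhaloalkanes and sulfonyl halides to bicyclobutanes, should give the C5–C6 adduct with bromine on C10, F2. Slow addition of Bu3SnH with AIBN in refluxing benzene should regenerate the C10 radical, which closes onto C9 of the enone (7-endo) and takes hydrogen at C8 to give 16. Without the tether the closure is not directed, so the cage with the lactone bridge on the C4 side F3 is expected as well and would be removed by chromatography.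

Step 4. The metal carbene may open the cyclopropene or dimerise instead of adding to the double bond, and the ester may enter with poor exo selectivity. The fallback adds the second carbene to the cyclopropene ester, the substrate class of the classical double addition, and takes the asymmetry from an enzyme; it sets out from 3 (racemic material suffices) and comes back at 6. Copper-catalysed addition of ethyl diazoacetate to 3 should give the meso diester diethyl 1-methylbicyclo[1.1.0]butane-2-exo,4-exo-dicarboxylate F4. Enantiotopic-group-selective hydrolysis with pig liver esterase in pH 7 buffer (or with a lipase of the required preference) should give the mono-acid F5. Reduction of the acid through its mixed anhydride (isobutyl chloroformate, N-methylmorpholine; NaBH4) should give ethyl 4-exo-(hydroxymethyl)-1-methylbicyclo[1.1.0]butane-2-exo-carboxylate F6, and silylation with TBSCl and imidazole then gives 6.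

Step 14. Acylation of the two hindered secondary hydroxyls may be slow, and forcing may isomerise angeloyl to tigloyl. The fallback builds the Z double bonds on the substrate; it sets out from 23 and comes back at 25. Esterification of 23 with 2-[bis(2,2,2-trifluoroethoxy)phosphoryl]propanoic acid (DCC, DMAP, CH2Cl2) should give the bis(phosphonopropionate) F7. Still–Gennari olefination with acetaldehyde (KHMDS, 18-crown-6, THF, −78 °C) should then give 25 with Z geometry in both esters.

Further compounds
F1 | step 8 | 3-bromo-3-methyl-2H-pyran-2,4(3H)-dione | CC1(Br)C(=O)C=COC1=O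
F2 | step 8 | C5–C6 bromine-transfer adduct of 9 and F1, bromine on C10 (mixture at C6 and C10) | CC1(Br)[C@@H](CO)[C@@H]([C@H]1C(C)=O)C1(C)C(=O)C=COC1=O
F3 | step 8 | diastereomer of 16 with the lactone bridge on the C4 side | O=C1C[C@H](OC3=O)[C@]2(C)[C@@H](CO)[C@@H]([C@H]2C(C)=O)[C@@]13C
F4 | step 4 | diethyl 1-methylbicyclo[1.1.0]butane-2-exo,4-exo-dicarboxylate (meso) | CCOC(=O)[C@H]1[C@@H]2[C@@H](C(=O)OCC)[C@]12C
F5 | step 4 | mono-acid of F4 with the free acid on the future C4 wing | OC(=O)[C@H]1[C@@H]2[C@@H](C(=O)OCC)[C@]12C
F6 | step 4 | ethyl 4-exo-(hydroxymethyl)-1-methylbicyclo[1.1.0]butane-2-exo-carboxylate | OC[C@H]1[C@@H]2[C@@H](C(=O)OCC)[C@]12C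
F7 | step 14 | 7,9-bis{2-[bis(2,2,2-trifluoroethoxy)phosphoryl]propanoyl} ester of 23 | CC(P(=O)(OCC(F)(F)F)OCC(F)(F)F)C(=O)O[C@@H]1C[C@@H](OC(=O)C(C)P(=O)(OCC(F)(F)F)OCC(F)(F)F)[C@]2(C)[C@@H]3[C@@H]([C@H]2C(=O)C[C@H]3C)[C@@]1(C)CO[Si](c1ccccc1)(c1ccccc1)C(C)(C)C
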